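The five-membered ring of the indane (C1, C2, C3, C3a, C7a) is cut at both bonds that tie it to resorcinol ring A, C7a–C1 and C3a–C3. One palladium/norbornene (Catellani) annulation makes both. 1-Iodo-2,4-dimethoxybenzene is acylated at its only free ortho C–H (future C7a, meta to both oxygens) and then closes at the iodide carbon (future C3a) by an ipso-Heck reaction. It exploits the adjacency of these two electronically unlike ring A carbons. The precursor is an acyclic (E)-2,3-diarylacrylic anhydride, the product a flat 2,3-diarylindenone. Reduction with 1,3-hydrogen transfer sets C3, equilibration sets C2 and C1, and a late catalyst-controlled ketone reduction sets the carbinol.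

Key step: step 3

Remark on numbering: C1 carries the side chain, C2 the 3,5-dioxygenated aryl group and C3 the 4-oxygenated aryl group. C3a and C7a are the fusion carbons and ring A is the fused resorcinol ring. The target is (1R,2S,3R) with an (R)-carbinol, and the three ring substituents are all trans.
Assumption: for the C1 nitrile and the C1 aryl ketone, the all-trans arrangement of the three adjacent bulky ring substituents is taken as the thermodynamic one.

Step 1
Reactants: 1 3,5-dimethoxyphenylacetic acid; 2 4-methoxybenzaldehyde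
Product: 3 (E)-2-(3,5-dimethoxyphenyl)-3-(4-methoxyphenyl)prop-2-enoic acid (the two aryl groups cis)
Conditions: Ac2O, Et3N, 110 °C; then H2O, 90 °C; crystallisation
Reagents that add atoms: none
Why: Perkin condensation (Oglialoro variant): 1, activated and enolised by Ac2O/Et3N, adds to 2 and loss of acetate should give mainly the (E)-acid, which is purified by crystallisation; no stereocentre is formed.

Step 2
Reactants: 3 (E)-2-(3,5-dimethoxyphenyl)-3-(4-methoxyphenyl)prop-2-enoic acid (two molecules)
Product: 4 (E)-2-(3,5-dimethoxyphenyl)-3-(4-methoxyphenyl)prop-2-enoic anhydride (symmetric, both alkenes E)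
Conditions: DCC (0.5 equiv), CH2Cl2, 0 °C → rt; filtration
Reagents that add atoms: none
Why: Carbodiimide-mediated dehydration of a carboxylic acid to its symmetric anhydride is standard, runs under neutral conditions and leaves the (E)-alkenes untouched.

Step 3
Reactants: 4 (E)-2-(3,5-dimethoxyphenyl)-3-(4-methoxyphenyl)prop-2-enoic anhydride; 5 1-iodo-2,4-dimethoxybenzene
Product: 6 2-(3,5-dimethoxyphenyl)-4,6-dimethoxy-3-(4-methoxyphenyl)-1H-inden-1-one
Conditions: Pd(OAc)2 (10 mol %), P(2-furyl)3 (25 mol %), norbornene (1 equiv), Cs2CO3, toluene, 100 °C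
Reagents that add atoms: none
Why: Zerovalent palladium inserts into the C–I bond of 5, norbornene carbopalladation and base-assisted C–H palladation at the only free ortho position give an aryl–norbornyl palladacycle, and this is acylated by 4 (oxidative addition of the acyl C–O bond to tetravalent palladium, then reductive elimination) to form C7a–C1; β-carbon elimination then expels norbornene and leaves palladium on the former iodide carbon, which adds across the pendant enone C=C to form C3a–C3, and β-hydride elimination, after face exchange through the oxygen-bound palladium enolate, releases 6. The closest known reaction type is the Catellani ortho-acylation with ipso-Heck termination, which is established as an indenone annulation of aryl iodides with α,β-unsaturated acid anhydrides. One ring is closed, the five-membered ring C1–C2–C3–C3a–C7a, by a formal 5-endo-trig migratory insertion (aryl to the β-carbon of the enone), which the (E)-geometry of 4 helps because it puts the small vinylic hydrogen and not the anisyl group on the inside of the closing U-shaped aryl vinyl ketone. No stereocentre is formed, since 6 is planar; the step fixes the constitution only and the four stereocentres follow in steps 4 to 9. The step needs site selectivity on the arene, and the substrate secures it: the C2 methoxy group of 5 blocks one ortho position, so acylation can only occur at C6 (meta to both oxygens, a site that Friedel–Crafts chemistry cannot reach), and the same group supplies the ortho substituent that drives norbornene extrusion after a single functionalisation. It also needs chemoselectivity (norbornene insertion before any direct Heck reaction), which rests on strained norbornene inserting faster than the hindered trisubstituted alkene of 4.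

Step 4
Reactants: 6 2-(3,5-dimethoxyphenyl)-4,6-dimethoxy-3-(4-methoxyphenyl)-1H-inden-1-one
Product: 7 (1S)-2-(3,5-dimethoxyphenyl)-4,6-dimethoxy-3-(4-methoxyphenyl)-1H-inden-1-ol
Conditions: (R)-2-methyl-CBS-oxazaborolidine (15 mol %), BH3·SMe2, toluene/THF, −20 °C; MeOH quench
Reagents that add atoms: none
Why: Corey–Bakshi–Shibata reduction, a 1,2-selective reduction of the non-enolisable enone: the C2 flank with its aryl group acts as the large substituent and the flat benzo flank as the small one, so the (R)-catalyst should deliver hydride to the face that gives the (1S)-alcohol.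

Step 5
Reactants: 7 (1S)-2-(3,5-dimethoxyphenyl)-4,6-dimethoxy-3-(4-methoxyphenyl)-1H-inden-1-ol
Product: 9 (2R,3R)-2-(3,5-dimethoxyphenyl)-4,6-dimethoxy-3-(4-methoxyphenyl)indan-1-one (trans), via enol 8 (not isolated)
Conditions: DABCO (0.3 equiv), THF, 60 °C
Reagents that add atoms: none
Why: Base-catalysed stereospecific 1,3-proton transfer of a 3-arylindenol: DABCO removes the acidic C1–H, the ammonium ion stays on the same face of the indenyl anion in a tight ion pair and returns the proton suprafacially to C3, which sets C3 as S, after which enol 8 ketonises and the base equilibrates the acidic C2 to the more stable trans (2R) arrangement.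

Step 6
Reactants: 9 (2R,3R)-2-(3,5-dimethoxyphenyl)-4,6-dimethoxy-3-(4-methoxyphenyl)indan-1-one
Product: 10 (1R,2S,3R)-2-(3,5-dimethoxyphenyl)-4,6-dimethoxy-3-(4-methoxyphenyl)indane-1-carbonitrile (all-trans)
Conditions: TosMIC, KOt-Bu, DME/EtOH, 0 → 40 °C
Reagents that add atoms: TosMIC (p-toluenesulfonylmethyl isocyanide), SMILES Cc1ccc(cc1)S(=O)(=O)C[N+]#[C-]
Why: Van Leusen reductive cyanation: the TosMIC anion, a weaker base than the enolate of 9, adds to the ketone, and cyclisation, ring opening and loss of formate and sulfinate give the nitrile, whose acidic C1–H is equilibrated by the alkoxide so that the cyano group ends trans to the C2 aryl group (1R).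

Step 7
Reactants: 10 (1R,2S,3R)-2-(3,5-dimethoxyphenyl)-4,6-dimethoxy-3-(4-methoxyphenyl)indane-1-carbonitrile; 11 4-methoxyphenylmagnesium bromide (THF solution)
Product: 13 [(1R,2S,3R)-2-(3,5-dimethoxyphenyl)-4,6-dimethoxy-3-(4-methoxyphenyl)indan-1-yl](4-methoxyphenyl)methanone, via ketimine 12 (not isolated)
Conditions: 11 (3 equiv), CuBr (5 mol %), THF, reflux; then 2 M HCl, THF, 50 °C
Reagents that add atoms: water, SMILES O
Why: Copper-catalysed Grignard addition to a nitrile followed by acid hydrolysis of ketimine 12 gives the aryl ketone, and C1, which stays epimerisable through the enamine and enol forms, remains in the thermodynamically preferred all-trans (1R) arrangement.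

Step 8
Reactants: 13 [(1R,2S,3R)-2-(3,5-dimethoxyphenyl)-4,6-dimethoxy-3-(4-methoxyphenyl)indan-1-yl](4-methoxyphenyl)methanone
Product: 14 [(1R,2S,3R)-2-(3,5-dihydroxyphenyl)-4,6-dihydroxy-3-(4-hydroxyphenyl)indan-1-yl](4-hydroxyphenyl)methanone
Conditions: BBr3 (12 equiv), CH2Cl2, −78 °C → rt; ice/water quench
Reagents that add atoms: none
Why: Lewis-acid cleavage of aryl methyl ethers with BBr3 is placed at the ketone stage because the deactivated 4-oxygenated aryl ketone tolerates it whereas the later 4-hydroxybenzylic alcohol would ionise; C2 and C3 carry no acidic hydrogen and C1 is already in its thermodynamic configuration.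

Step 9
Reactants: 14 [(1R,2S,3R)-2-(3,5-dihydroxyphenyl)-4,6-dihydroxy-3-(4-hydroxyphenyl)indan-1-yl](4-hydroxyphenyl)methanone
Product: 17 (1R,2S,3R)-2-(3,5-dihydroxyphenyl)-1-[(R)-hydroxy(4-hydroxyphenyl)methyl]-3-(4-hydroxyphenyl)indane-4,6-diol, via silylated ketone 15 (not isolated), via silylated carbinol 16 (not isolated)
Conditions: HMDS, cat. Me3SiCl, MeCN, 60 °C, evaporation; 2-methyl-CBS-oxazaborolidine (0.5 equiv, the enantiomer that furnishes the (R)-carbinol), BH3·SMe2, toluene, −20 → 0 °C; MeOH, cat. K2CO3, 0 °C, pH 7 buffer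
Reagents that add atoms: hexamethyldisilazane, SMILES C[Si](C)(C)N[Si](C)(C)C (its Me3Si groups stand only in 15 and 16)
Why: Corey–Bakshi–Shibata reduction on the transiently silylated ketone: the conjugated aryl group acts as the large and the indanyl group as the small substituent on the catalyst, whose enantiomer is chosen to deliver hydride to the face that gives the (R)-carbinol, the same face that the Felkin–Anh model favours (C7a anti to the incoming hydride, attack past C1–H and away from the peri C7–H), and the silyl ethers fall off on methanolysis under conditions too mild to ionise the 4-hydroxybenzylic alcohol.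

Compound list
1 | 3,5-dimethoxyphenylacetic acid | COc1cc(CC(=O)O)cc(OC)c1 | starting material
2 | 4-methoxybenzaldehyde | COc1ccc(C=O)cc1 | starting material
3 | (E)-2-(3,5-dimethoxyphenyl)-3-(4-methoxyphenyl)prop-2-enoic acid | O=C(O)/C(c1cc(OC)cc(OC)c1)=C/c1ccc(OC)cc1 | intermediate
4 | (E)-2-(3,5-dimethoxyphenyl)-3-(4-methoxyphenyl)prop-2-enoic anhydride | O=C(OC(=O)/C(c1cc(OC)cc(OC)c1)=C/c1ccc(OC)cc1)/C(c1cc(OC)cc(OC)c1)=C/c1ccc(OC)cc1 | intermediate
5 | 1-iodo-2,4-dimethoxybenzene | COc1ccc(I)c(OC)c1 | starting material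
6 | 2-(3,5-dimethoxyphenyl)-4,6-dimethoxy-3-(4-methoxyphenyl)-1H-inden-1-one | O=C1C(c2cc(OC)cc(OC)c2)=C(c2ccc(OC)cc2)c2c1cc(OC)cc2OC | intermediate
7 | (1S)-2-(3,5-dimethoxyphenyl)-4,6-dimethoxy-3-(4-methoxyphenyl)-1H-inden-1-ol | O[C@@H]1C(c2cc(OC)cc(OC)c2)=C(c2ccc(OC)cc2)c2c1cc(OC)cc2OC | intermediate
8 | enol of 9 (C1–OH, C1=C2 double bond, C3 configured as in 9) | OC1=C(c2cc(OC)cc(OC)c2)[C@H](c2ccc(OC)cc2)c2c1cc(OC)cc2OC | intermediate (not isolated)
9 | (2R,3R)-2-(3,5-dimethoxyphenyl)-4,6-dimethoxy-3-(4-methoxyphenyl)indan-1-one | O=C1[C@@H](c2cc(OC)cc(OC)c2)[C@H](c2ccc(OC)cc2)c2c1cc(OC)cc2OC | intermediate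
10 | (1R,2S,3R)-2-(3,5-dimethoxyphenyl)-4,6-dimethoxy-3-(4-methoxyphenyl)indane-1-carbonitrile | N#C[C@@H]1[C@@H](c2cc(OC)cc(OC)c2)[C@H](c2ccc(OC)cc2)c2c1cc(OC)cc2OC | intermediate
11 | 4-methoxyphenylmagnesium bromide | COc1ccc([Mg]Br)cc1 | starting material
12 | N-unsubstituted ketimine of 13 (ring stereocentres as in 13) | N=C(c1ccc(OC)cc1)[C@@H]1[C@@H](c2cc(OC)cc(OC)c2)[C@H](c2ccc(OC)cc2)c2c1cc(OC)cc2OC | intermediate (not isolated)
13 | [(1R,2S,3R)-2-(3,5-dimethoxyphenyl)-4,6-dimethoxy-3-(4-methoxyphenyl)indan-1-yl](4-methoxyphenyl)methanone | O=C(c1ccc(OC)cc1)[C@@H]1[C@@H](c2cc(OC)cc(OC)c2)[C@H](c2ccc(OC)cc2)c2c1cc(OC)cc2OC | intermediate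
14 | [(1R,2S,3R)-2-(3,5-dihydroxyphenyl)-4,6-dihydroxy-3-(4-hydroxyphenyl)indan-1-yl](4-hydroxyphenyl)methanone | O=C(c1ccc(O)cc1)[C@@H]1[C@@H](c2cc(O)cc(O)c2)[C@H](c2ccc(O)cc2)c2c1cc(O)cc2O | intermediate
15 | hexakis(trimethylsilyl) ether of 14 | O=C(c1ccc(O[Si](C)(C)C)cc1)[C@@H]1[C@@H](c2cc(O[Si](C)(C)C)cc(O[Si](C)(C)C)c2)[C@H](c2ccc(O[Si](C)(C)C)cc2)c2c1cc(O[Si](C)(C)C)cc2O[Si](C)(C)C | intermediate (not isolated)
16 | hexakis(trimethylsilyl) aryl ether of 17, (R)-carbinol free | O[C@@H](c1ccc(O[Si](C)(C)C)cc1)[C@@H]1[C@@H](c2cc(O[Si](C)(C)C)cc(O[Si](C)(C)C)c2)[C@H](c2ccc(O[Si](C)(C)C)cc2)c2c1cc(O[Si](C)(C)C)cc2O[Si](C)(C)C | intermediate (not isolated)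
17 | (1R,2S,3R)-2-(3,5-dihydroxyphenyl)-1-[(R)-hydroxy(4-hydroxyphenyl)methyl]-3-(4-hydroxyphenyl)indane-4,6-diol (CNP0214825.1) | Oc1ccc([C@@H]2c3c(O)cc(O)cc3[C@H]([C@@H](O)c3ccc(O)cc3)[C@H]2c2cc(O)cc(O)c2)cc1 | target

Total step count: 9. Longest linear sequence: 9 steps (from 1 or 2 to 17).

Steps most likely to fail

1. Step 6. Enolisation of the acidic 2-aryl ketone and steric shielding of C1 may stop the addition of the TosMIC anion. The fallback sets out from 9 and comes back to the route at 13, so it also bypasses step 7.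
 - The weakly basic organocerium reagent from 4-methoxybenzylmagnesium chloride and CeCl3 (THF, −78 → 0 °C) should add to 9 anti to the C2 aryl group. This gives the tertiary alcohol (1S,2R,3R)-1-(4-methoxybenzyl)indan-1-ol F1.
 - Syn elimination with the Burgess reagent cannot reach C2–H, which lies trans to the hydroxyl group. It should therefore give the exocyclic (E)-4-methoxybenzylidene indane F2.
 - Hydroboration (BH3·THF) and oxidation (H2O2, NaOH) put oxygen on the less substituted exocyclic carbon and give the secondary alcohol F3. Its configurations at C1 and at the carbinol carbon do not matter.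
 - Dess–Martin oxidation gives mainly the C1-epimeric aryl ketone F4, which DBU equilibrates to 13.

2. Step 7. Deprotonation of the benzylic C1–H of 10 by the Grignard reagent may outrun addition to the nitrile, and the hindered ketimine may resist hydrolysis. The fallback sets out from 10 and comes back at 13.
 - Partial reduction with DIBAL-H (toluene, −78 °C) and hydrolysis give the all-trans indane-1-carbaldehyde F5.
 - 11 adds at −78 °C to this far more electrophilic carbonyl group and gives the hexamethyl ether carbinol F6 as a mixture of carbinol epimers.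
 - Dess–Martin oxidation converges both epimers on 13.

3. Step 9. Facial selectivity may be poor if the bulky indanyl group competes with the aryl group for the role of the large substituent. Early loss of the labile silyl ethers would also let free phenols consume borane. The fallback sets out from 14 and comes back at 17.
 - Benzylation (BnBr, K2CO3, DMF) gives the hexabenzyl ether ketone F7.
 - Noyori asymmetric hydrogenation (RuCl2[(S)-xylbinap][(S)-daipen], KOt-Bu, i-PrOH, H2) distinguishes aryl from alkyl rather than large from small. It should give the (R)-configured hexabenzyl ether carbinol F8.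
 - Neutral hydrogenolysis (H2, Pd/C, EtOAc/THF) removes the benzyl ethers faster than the benzylic hydroxyl group and gives 17.

Further compounds
F1 | step 6 | (1S,2R,3R)-2-(3,5-dimethoxyphenyl)-4,6-dimethoxy-1-(4-methoxybenzyl)-3-(4-methoxyphenyl)indan-1-ol | O[C@@]1(Cc2ccc(OC)cc2)[C@@H](c2cc(OC)cc(OC)c2)[C@H](c2ccc(OC)cc2)c2c1cc(OC)cc2OC
F2 | step 6 | (1E,2R,3R)-2-(3,5-dimethoxyphenyl)-4,6-dimethoxy-1-(4-methoxybenzylidene)-3-(4-methoxyphenyl)indane | COc1ccc(/C=C2\[C@@H](c3cc(OC)cc(OC)c3)[C@H](c3ccc(OC)cc3)c3c2cc(OC)cc3OC)cc1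
F3 | step 6 | [2-(3,5-dimethoxyphenyl)-4,6-dimethoxy-3-(4-methoxyphenyl)indan-1-yl](4-methoxyphenyl)methanol, C2 and C3 as in 13, C1 and carbinol carbon undefined | OC(c1ccc(OC)cc1)C1[C@@H](c2cc(OC)cc(OC)c2)[C@H](c2ccc(OC)cc2)c2c1cc(OC)cc2OC
F4 | step 6 | [(1S,2S,3R)-2-(3,5-dimethoxyphenyl)-4,6-dimethoxy-3-(4-methoxyphenyl)indan-1-yl](4-methoxyphenyl)methanone (C1 epimer of 13) | O=C(c1ccc(OC)cc1)[C@H]1[C@@H](c2cc(OC)cc(OC)c2)[C@H](c2ccc(OC)cc2)c2c1cc(OC)cc2OC
F5 | step 7 | (1R,2S,3R)-2-(3,5-dimethoxyphenyl)-4,6-dimethoxy-3-(4-methoxyphenyl)indane-1-carbaldehyde | O=C[C@@H]1[C@@H](c2cc(OC)cc(OC)c2)[C@H](c2ccc(OC)cc2)c2c1cc(OC)cc2OC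
F6 | step 7 | [(1R,2S,3R)-2-(3,5-dimethoxyphenyl)-4,6-dimethoxy-3-(4-methoxyphenyl)indan-1-yl](4-methoxyphenyl)methanol, both carbinol epimers | OC(c1ccc(OC)cc1)[C@@H]1[C@@H](c2cc(OC)cc(OC)c2)[C@H](c2ccc(OC)cc2)c2c1cc(OC)cc2OC
F7 | step 9 | hexabenzyl ether of 14 | O=C(c1ccc(OCc2ccccc2)cc1)[C@@H]1[C@@H](c2cc(OCc3ccccc3)cc(OCc3ccccc3)c2)[C@H](c2ccc(OCc3ccccc3)cc2)c2c1cc(OCc1ccccc1)cc2OCc1ccccc1
F8 | step 9 | hexabenzyl aryl ether of 17, (R)-carbinol free | O[C@@H](c1ccc(OCc2ccccc2)cc1)[C@@H]1[C@@H](c2cc(OCc3ccccc3)cc(OCc3ccccc3)c2)[C@H](c2ccc(OCc3ccccc3)cc2)c2c1cc(OCc1ccccc1)cc2OCc1ccccc1
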